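## Structural features

Numbering used throughout: C1 is the quaternary oxirane carbon that carries C7H2–OBz, C2 is the carbinol carbon, C3 carries the ring benzoate, C4=C5 is the alkene and C6 is the oxirane CH; O-2, O-3 and O-7 are the oxygens on C2, C3 and C7. The only carbocycle is a cyclohexene, cis-fused along C1–C6 to an oxirane (7-oxabicyclo[4.1.0]hept-4-ene). Because C5 is bonded to C6, the array O–C1–C6–C5=C4 is a vinyl oxirane. The four stereocentres C6, C1, C2 and C3 stand in a row, (1R,2S,3S,6S): C7, O-2 and O-3 lie on one face (β) and the oxirane oxygen on the other (α), so O-2 and O-3 are cis to each other and anti to the oxirane. Every ring carbon is sp2 or oxygen-bearing, and the seven skeletal carbons are those of a benzoic ester, so the core is a benzene ring that has taken up three oxygen atoms. The fragile points are four: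
- the vinyl oxirane (acid, SN2′ opening, zerovalent palladium);
- the free O-2–H, which is anti to the C1–O bond (Payne rearrangement under base);
- the two benzoates within reach of O-2 (acyl shift from O-3 or O-7);
- the escape to an arene by loss of water or benzoic acid.

The real difficulty is to put one oxygen on the more hindered C1=C6 edge of a diene, on the face away from the cis-diol, creating the quaternary centre C1 without touching C4=C5, and then to tell O-3 from O-2. The key step exploits the 1,4 relation across the ring between the oxygen on C1 and the alkene terminus C4: O–C1–C6–C5=C4 is exactly what a C1–O–O–C4 endoperoxide with a C5=C6 bond leaves behind when the oxygen on C4 is removed with allylic shift.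

## Logic of the disconnections

**10 to 9.** The acyl–oxygen bond at O-3 is cut. A benzoate next to a free cis hydroxyl can migrate, so this pair should exist only in the last flask. The gain is that O-2 and O-3 need not be told apart earlier and can share one protecting group. The forward step must acylate O-3, which is flanked by the sp2 carbon C4, in preference to O-2, which is wedged between C3 and the quaternary C1.

**9 to 8.** The two O–Si bonds are cut. Bulky ethers on O-2 and O-3 are wanted in the key step as a screen for the β face. The gain is a lipophilic substrate free of hydroxyl groups. The forward cleavage must be close to neutral, because an O-2 alkoxide could start oxirane migration or acyl transfer.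

**8 to 5, by way of 7 and 6.** This is the key disconnection.
- In the retro sense the C6–O bond of the oxirane is cut, the π bond moves back from C4=C5 to C5=C6, and an oxygen is placed on C4 and joined to the oxygen on C1. This gives 6. Then C1–O and C4–O are cut together in a retro-[4+2] step.
- In one sentence: 8 is made by adding singlet oxygen across C1 and C4 of 5 and letting a phosphine pull the C4 oxygen out of 6, with allylic closure of the oxirane.
- The cut is made here because the diene then reacts as one unit, so the question of which alkene is oxidised does not arise.
- The gain is the loss of the three-membered ring, of the quaternary centre C1 and of C6. A flat conjugated diene with two stereocentres remains.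
- The demands are α-face attack of singlet oxygen and attack of the phosphine at the oxygen on C4.

**5 to 4.** The acyl–oxygen bond at O-7 is cut. The benzoate cannot be present earlier, since it would not survive the hydride step. The forward step is a plain acylation of the only free hydroxyl.

**4 to 3.** The two C7–H bonds are cut and C7 returns to the ester level. With an ester on C1, the ring carries the substituent that the dearomatising enzyme accepts. The forward step needs 1,2-selective hydride delivery to a dienoate.

**3 to 2.** The two O–Si bonds are cut. The forward step must be basic or neutral, since the diene-diol dehydrates to a phenol in acid.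

**2 to 1.** The C2–O and C3–O bonds are cut and the ring is re-aromatised. The last two stereocentres vanish, and all seven skeletal carbons arrive in one flat, cheap compound. The forward step must add two oxygens cis to the bond next to the ester-bearing carbon, on one face only.

## Other disconnections considered

**Alternative 1:** (the first that comes to mind)
- Cut: both oxirane C–O bonds at once.
- Forward key step: peracid epoxidation of the C1=C6 bond of the acetonide-protected dienyl benzoate A1 to the oxirane A2, followed by acetonide removal and benzoylation at O-3.
- Grounds for preferring the chosen plan: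
  - The peracid has to choose between two alkenes of similar nucleophilicity. C1=C6 is trisubstituted but is deactivated inductively by O-7 and O-2 and is hindered, while C4=C5 is open.
  - A2 still holds an alkene that can be oxidised again.
  - The carboxylic acid set free can open the allylic oxirane.
  - The acetonide can only be removed with aqueous acid, which the vinyl oxirane should not survive.
  - The chosen plan needs the same number of steps, avoids the alkene competition and runs under neutral conditions.

**Alternative 2:**
- Cut: the C4=C5 double bond.
- Forward key step: ring-closing metathesis of the carbohydrate-derived acyclic 1,7-diene A3 with the second-generation Grubbs catalyst to give the cyclohexenediol A4. Sulfonylation of the C6 hydroxyl and SN2 closure by the C1 hydroxyl then follow.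
- Grounds for preferring the chosen plan:
  - The metathesis forms a bond that carries no stereochemical information.
  - All four stereocentres, the tertiary carbinol C1 among them, would have to be set one by one in an open chain by additions to carbonyl groups.
  - The route would be roughly twice as long.
  - It ends with the same clash between acetonide removal and the vinyl oxirane.

**Alternative 3:**
- Cut: C2–O and C3–O, starting from an arene oxide.
- Forward key step: anti epoxidation of the C2=C3 bond of the arene oxide A5 to the diepoxide A6, then opening at the allylic C3 with benzoate.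
- Grounds for preferring the chosen plan:
  - A5 is in valence-tautomeric equilibrium with its oxepine, in which C1 and C6 are no longer stereocentres, so it cannot be kept as one enantiomer.
  - SN2 opening inverts C3 and leads to the trans-2,3 arrangement of A7, the C3 epimer of the target. A further inversion next to a vinyl oxirane would then be needed.

Key step: step 5

Assumption: the recombinant strain E. coli JM109(pDTG601A), which over-expresses toluene dioxygenase, is treated as an accessible biocatalyst and not as a starting material.

## Route

Step 1
Reactants: 1 ethyl benzoate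
Product: 2 ethyl (5S,6R)-5,6-dihydroxycyclohexa-1,3-diene-1-carboxylate
Conditions: E. coli JM109(pDTG601A) whole cells (toluene dioxygenase), IPTG, D-glucose feed, air, mineral salts medium pH 7, 35 °C; EtOAc extraction
Reagents that add atoms: dioxygen, O=O
Why: Enzymatic dearomatising cis-dihydroxylation by a Rieske-type arene dioxygenase, for which benzoate esters are accepted substrates; both atoms of one dioxygen molecule go to the same face of the ring bond next to the ester-bearing carbon. The active site fixes the regiochemistry and the absolute sense, so C2 and C3 are set together in the configuration that the target needs.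

Step 2
Reactants: 2 ethyl (5S,6R)-5,6-dihydroxycyclohexa-1,3-diene-1-carboxylate
Product: 3 ethyl (5S,6R)-5,6-bis(triethylsilyloxy)cyclohexa-1,3-diene-1-carboxylate
Conditions: Et3SiCl (2.5 equiv), imidazole, DMAP (cat.), DMF, 0 °C to rt
Reagents that add atoms: chlorotriethylsilane, CC[Si](Cl)(CC)CC
Why: Standard silyl ether formation under basic conditions, which the acid-labile diene-diol tolerates; no stereocentre is touched. The two ethers block dehydration to a phenol, slow the Diels–Alder dimerisation of the diene and later screen the β face.

Step 3
Reactants: 3 ethyl (5S,6R)-5,6-bis(triethylsilyloxy)cyclohexa-1,3-diene-1-carboxylate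
Product: 4 [(5S,6R)-5,6-bis(triethylsilyloxy)cyclohexa-1,3-dien-1-yl]methanol
Conditions: i-Bu2AlH (2.3 equiv), CH2Cl2, −78 °C; aq. potassium sodium tartrate
Reagents that add atoms: none
Why: 1,2-Reduction of a conjugated ester to the allylic alcohol with i-Bu2AlH; silyl ethers and the diene are inert at −78 °C and no stereocentre is touched.

Step 4
Reactants: 4 [(5S,6R)-5,6-bis(triethylsilyloxy)cyclohexa-1,3-dien-1-yl]methanol
Product: 5 [(5S,6R)-5,6-bis(triethylsilyloxy)cyclohexa-1,3-dien-1-yl]methyl benzoate
Conditions: BzCl, pyridine, DMAP (cat.), CH2Cl2, 0 °C
Reagents that add atoms: benzoyl chloride, O=C(Cl)c1ccccc1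
Why: Nucleophile-catalysed acylation of the only free, primary hydroxyl; the basic medium keeps the diene from aromatising.

Step 5
Reactants: 5 [(5S,6R)-5,6-bis(triethylsilyloxy)cyclohexa-1,3-dien-1-yl]methyl benzoate
Product: 8 [(1S,2S,3S,6S)-2,3-bis(triethylsilyloxy)-7-oxabicyclo[4.1.0]hept-4-en-1-yl]methyl benzoate, via endoperoxide 6 (not isolated), via oxyphosphonium alkoxide 7 (not isolated)
Conditions: O2 (1 atm), meso-tetraphenylporphyrin (cat.), white LED, dry CH2Cl2, −20 °C; Ar purge; then PPh3 (1.05 equiv), −20 °C to rt, one pot
Reagents that add atoms: dioxygen, O=O
Why: Sensitised singlet oxygen adds suprafacially to C1 and C4 of the ring-locked s-cis diene of 5 in a concerted [4+2] cycloaddition (photooxygenation of a cyclic 1,3-diene), which closes the 1,2-dioxane ring of the strained 2,3-dioxabicyclo[2.2.2]oct-5-ene 6. The two Et3SiO groups on C2 and C3 cover the β face, so singlet oxygen should enter from the α face and set the quaternary centre C1 (and the transient centre C4) anti to them; the locked s-cis geometry should let the cycloaddition outrun the ene reaction at the hydrogens on C7, C2 and C3. PPh3 then attacks the weak O–O bond in a displacement at oxygen, the known deoxygenation of unsaturated 1,4-endoperoxides by trivalent phosphorus to 1,3-diene monoepoxides. The regioselectivity that the step needs is attack at the oxygen on the secondary carbon C4: the line of approach to the oxygen on C1 is screened by the CH2OBz group, and the tertiary alkoxide that leaves is stabilised inductively by that group, which gives 7. In 7 the C1 alkoxide attacks C6 in a syn SN2′ displacement (3-exo-trig closure of the oxirane), the π bond moves from C5=C6 to C4=C5 and Ph3P=O leaves from C4. C6 is set by the tether, because the oxygen is held on the α face of C1 and can reach only the α face of C6, so the oxirane is cis-fused and anti to O-2 and O-3. Cleavage of the peroxide bond, relief of the bicyclic strain and formation of the P=O bond drive the collapse under neutral, metal-free conditions that benzoate, silyl ethers and vinyl oxirane tolerate. Because the diene reacts as one unit and C4=C5 appears only after the oxidant has been purged, neither competition between the two alkenes nor over-oxidation can arise.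

Step 6
Reactants: 8 [(1S,2S,3S,6S)-2,3-bis(triethylsilyloxy)-7-oxabicyclo[4.1.0]hept-4-en-1-yl]methyl benzoate
Product: 9 [(1R,2S,3S,6S)-2,3-dihydroxy-7-oxabicyclo[4.1.0]hept-4-en-1-yl]methyl benzoate
Conditions: Bu4NF/AcOH (1:1, 2.5 equiv), THF, 0 °C to rt
Reagents that add atoms: none
Why: Fluoride-induced cleavage of triethylsilyl ethers, driven by the Si–F bond. The acetic acid buffer protonates each alkoxide as it forms, so that neither Payne rearrangement from O-2 nor benzoyl transfer from O-7 should start, and the medium is too weakly acidic to open the vinyl oxirane.

Step 7
Reactants: 9 [(1R,2S,3S,6S)-2,3-dihydroxy-7-oxabicyclo[4.1.0]hept-4-en-1-yl]methyl benzoate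
Product: 10 [(1R,2S,3S,6S)-3-benzoyloxy-2-hydroxy-7-oxabicyclo[4.1.0]hept-4-en-1-yl]methyl benzoate (target)
Conditions: BzCl (1.05 equiv), pyridine, CH2Cl2, −40 °C
Reagents that add atoms: benzoyl chloride, O=C(Cl)c1ccccc1
Why: Kinetically controlled site-selective acylation: O-3 is an allylic secondary hydroxyl next to the sp2 carbon C4, whereas O-2 is wedged between C3 and the quaternary C1, whose CH2OBz arm lies on the same face. Low temperature and one equivalent of acylating agent should hold back the second acylation and acyl migration; no stereocentre is touched.

## Compound list

1 | ethyl benzoate | CCOC(=O)c1ccccc1 | starting material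
2 | ethyl (5S,6R)-5,6-dihydroxycyclohexa-1,3-diene-1-carboxylate | CCOC(=O)C1=CC=C[C@H](O)[C@@H]1O | intermediate
3 | ethyl (5S,6R)-5,6-bis(triethylsilyloxy)cyclohexa-1,3-diene-1-carboxylate | CCOC(=O)C1=CC=C[C@H](O[Si](CC)(CC)CC)[C@@H]1O[Si](CC)(CC)CC | intermediate
4 | [(5S,6R)-5,6-bis(triethylsilyloxy)cyclohexa-1,3-dien-1-yl]methanol | OCC1=CC=C[C@H](O[Si](CC)(CC)CC)[C@@H]1O[Si](CC)(CC)CC | intermediate
5 | [(5S,6R)-5,6-bis(triethylsilyloxy)cyclohexa-1,3-dien-1-yl]methyl benzoate | O=C(OCC1=CC=C[C@H](O[Si](CC)(CC)CC)[C@@H]1O[Si](CC)(CC)CC)c1ccccc1 | intermediate
6 | [(1R,4R,7S,8S)-7,8-bis(triethylsilyloxy)-2,3-dioxabicyclo[2.2.2]oct-5-en-1-yl]methyl benzoate (endoperoxide, O–O bridge on the α face) | O=C(OC[C@@]12C=C[C@@H](OO1)[C@H](O[Si](CC)(CC)CC)[C@@H]2O[Si](CC)(CC)CC)c1ccccc1 | intermediate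
7 | oxyphosphonium alkoxide (betaine): cyclohex-5-ene with α-alkoxide and β-CH2OBz on C1, α-OP(+)Ph3 on C4, β-OSiEt3 on C2 and C3 | O=C(OC[C@]1([O-])C=C[C@@H](O[P+](c2ccccc2)(c2ccccc2)c2ccccc2)[C@H](O[Si](CC)(CC)CC)[C@@H]1O[Si](CC)(CC)CC)c1ccccc1 | intermediate
8 | [(1S,2S,3S,6S)-2,3-bis(triethylsilyloxy)-7-oxabicyclo[4.1.0]hept-4-en-1-yl]methyl benzoate | O=C(OC[C@]12O[C@H]1C=C[C@H](O[Si](CC)(CC)CC)[C@@H]2O[Si](CC)(CC)CC)c1ccccc1 | intermediate
9 | [(1R,2S,3S,6S)-2,3-dihydroxy-7-oxabicyclo[4.1.0]hept-4-en-1-yl]methyl benzoate | O=C(OC[C@]12O[C@H]1C=C[C@H](O)[C@@H]2O)c1ccccc1 | intermediate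
10 | [(1R,2S,3S,6S)-3-benzoyloxy-2-hydroxy-7-oxabicyclo[4.1.0]hept-4-en-1-yl]methyl benzoate | O=C(OC[C@]12O[C@H]1C=C[C@H](OC(=O)c1ccccc1)[C@@H]2O)c1ccccc1 | target

## Step count and least certain steps

Total step count: 7. Longest linear sequence: 7 (the route is fully linear).

**Step 5 (key step).** Several things may go wrong:
- The phosphine may attack the wrong peroxide oxygen, or a cyclic phosphorane may form reversibly and ionise at the tertiary allylic C1–O bond. In either case the oxirane would close at the C4–C5 end.
- Traces of water may hydrolyse the phosphorus intermediate, which stops the sequence at the ene-diol level.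
- The benzoyl group from O-7 or the silyl group from O-2 may transfer to the tertiary alkoxide before it closes.
- Singlet oxygen may attack partly from the β face.

The fallback sets out from 4 and comes back at 8. Hydroxyl-directed epoxidation with VO(acac)2 (cat.) and t-BuOOH in CH2Cl2 at 0 °C binds O-7 to vanadium. Oxygen can then be delivered only to the adjacent C1=C6 bond, and the silyl ether on C2 screens the β face. This should give the epoxy alcohol F1. Benzoylation of F1 (BzCl, pyridine, 0 °C) leads to 8.

**Step 7.** The acylation may discriminate poorly between the two cis hydroxyls, may run on to double acylation, or the benzoyl group may drift from O-3 to O-2 in the basic medium. The fallback sets out from 9 and comes back at 10. It replaces discrimination by the electrophile with activation of the nucleophile. The catalyst is 2-aminoethyl diphenylborinate, Ph2BOCH2CH2NH2 (cat.), used with i-Pr2NEt and BzCl in MeCN at rt. The cis-diol is bound reversibly as the cyclic borinate F2, in which only the boron-bound oxygens are activated and the less hindered one, O-3, should be acylated.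

**Step 6.** A transient O-2 alkoxide may trigger oxirane migration or take the benzoyl group from O-7, and fluoride or acetate may open the vinyl oxirane. The hindered ether on O-2 may also need long exposure. The fallback sets out from 5 and comes back at 9, and it moves the desilylation to a stage where no oxirane exists. Bu4NF/AcOH in THF converts 5 into the free diene-diol F3. Photooxygenation of F3 (O2, methylene blue, CH2Cl2/MeOH, −20 °C) uses a protic cosolvent to damp hydrogen-bond steering to the β face, and should give the endoperoxide F4. PPh3 then turns F4 directly into 9. The price is a weaker steric screen for the facial selectivity.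

## Further compounds

F1 | step 5 | [(1S,2S,3S,6S)-2,3-bis(triethylsilyloxy)-7-oxabicyclo[4.1.0]hept-4-en-1-yl]methanol | OC[C@]12O[C@H]1C=C[C@H](O[Si](CC)(CC)CC)[C@@H]2O[Si](CC)(CC)CC
F2 | step 7 | diisopropylethylammonium salt of the cyclic diphenylborinate of 9 (boron bridges O-2 and O-3) | O=C(OC[C@]12O[C@H]1C=C[C@@H]3O[B-](c4ccccc4)(c4ccccc4)O[C@H]23)c1ccccc1.CC[NH+](C(C)C)C(C)C
F3 | step 6 | [(5S,6R)-5,6-dihydroxycyclohexa-1,3-dien-1-yl]methyl benzoate | O=C(OCC1=CC=C[C@H](O)[C@@H]1O)c1ccccc1
F4 | step 6 | [(1R,4R,7S,8R)-7,8-dihydroxy-2,3-dioxabicyclo[2.2.2]oct-5-en-1-yl]methyl benzoate | O=C(OC[C@@]12C=C[C@@H](OO1)[C@H](O)[C@@H]2O)c1ccccc1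
A1 | alternative 1 | [(5S,6R)-5,6-(isopropylidenedioxy)cyclohexa-1,3-dien-1-yl]methyl benzoate | O=C(OCC1=CC=C[C@@H]2OC(C)(C)O[C@H]12)c1ccccc1
A2 | alternative 1 | α-oxirane of A1 at C1–C6 (2,3-O-isopropylidene derivative of 9) | O=C(OC[C@]12O[C@H]1C=C[C@@H]3OC(C)(C)O[C@H]23)c1ccccc1
A3 | alternative 2 | acyclic 1,7-diene: C1 tertiary carbinol with CH2OBz, C6 carbinol, C2/C3 acetonide, vinyl groups on C3 and C6 | C=C[C@@H](O)[C@@](O)(COC(=O)c1ccccc1)[C@H]1OC(C)(C)O[C@H]1C=C
A4 | alternative 2 | cyclohexene from A3: α-OH and β-CH2OBz on C1, β-OH on C6, β-acetonide on C2/C3, C4=C5 | O=C(OC[C@]1(O)[C@H](O)C=C[C@@H]2OC(C)(C)O[C@H]12)c1ccccc1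
A5 | alternative 3 | 1-(benzoyloxymethyl)benzene oxide (one enantiomer drawn, configurationally labile) | O=C(OC[C@]12O[C@H]1C=CC=C2)c1ccccc1
A6 | alternative 3 | anti-diepoxide: α-oxirane at C1–C6, β-oxirane at C2–C3, C4=C5 | O=C(OC[C@]12O[C@H]1C=C[C@@H]3O[C@H]23)c1ccccc1
A7 | alternative 3 | C3 epimer of 10 (trans-2,3 arrangement) | O=C(OC[C@]12O[C@H]1C=C[C@@H](OC(=O)c1ccccc1)[C@@H]2O)c1ccccc1
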